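Z formed per J lost is the ratio I reckon with here.

| flask | J | D | temperature | remark | time |
|---|---|---|---|---|---|
| noon | 1 M | 2 M | 95 °C | run made earlier |  |
| blue | 2.0 M | 2.00 M |  | at 125 °C until 3.0 min, from then on at 95 °C | 15 min |
| red | 2.0 M | 2.00 M | 95 °C |  | 15 min |
| ochre | 2.0 M | 2.00 M | 110 °C |  | 15 min |
| amber | 2.0 M | 2.00 M | 125 °C |  | 15 min |

noon run (percent of the J charged)

| time / min | Z / % | J / % |
|---|---|---|
| 0.250 | 0 | 97.9 |
| 0.667 | 1.3 | 95.0 |
| 1.33 | 4.4 | 88.2 |
| 2.00 | 9.5 | 80.4 |
| 2.50 | 14.5 | 72.2 |
| 4.00 | 22.8 | 56.3 |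
| 5.00 | 31.9 | 44.7 |

(scatter of a reading: 1 percentage point)

- percentages count the J that a species holds: one X counts as two
- solid, in amounts per volume of the solution: D
- reactions considered so far: J <-> G; G <-> E; Q + G -> Z; Q + E -> L; D <-> Q; 2 J -> X
- at the start none of D is in solution
- the earlier runs do not show what temperature does; that part of a forecast is a guess

1. the best flask by amount of Z, in percent of the J charged; "all alike" if 1.5 percentage points covers them all (blue / red / ochre / amber / all alike)
2. amount of Z at the end, in percent of the J charged, blue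
3. amount of Z at the end, in percent of the J charged, red
4. amount of Z at the end, in percent of the J charged, ochre
5. amount of Z at the end, in percent of the J charged, amber

Over the last three noon readings, 54.6% of the J lost turned up as Z; this Z formed per J lost is the Z share, the selectivity toward Z, and it is a reading with its scatter on it. I ask first for the end state. Z and L each take one Q, and the new flasks hold 1.00 equivalent of D per J, so the charge of D has room for the J, and Z at the end of a flask is its share times the J it has lost.

Then I ask how fast. Noon J falls at an average 0.161 min⁻¹, and at that pace red loses 91.1% in 15 min, which gives 49.7% Z. That leans high, since red sets the same D against 2.0 M of J, more than noon's 1 M.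

Now I turn the question round. For blue, ochre or amber to beat my figure for red, even with the whole charge lost, its share must stay above 49.7%, so on that figure heat may cost the share about 4.9 percentage points against the 54.6% read at 95 °C. That margin is thin, and the runs show nothing of temperature, so my guess is red.

The forecast puts ochre first, with blue 53%, red 50%, ochre 56% and amber 52%, and it expects that “side paths (E, L, X) probably gain”.

Red is best at 44.3%, above blue 24.9%, ochre 34.4% and amber 23.5%.

J ⇌ G (K = 0.00160, k = 0.0370 s⁻¹, Ea = 105 kJ mol⁻¹, ΔH = −5.00 kJ mol⁻¹); G ⇌ E (K = 2.60, k = 3.70 s⁻¹, Ea = 83.0 kJ mol⁻¹, ΔH = 34.0 kJ mol⁻¹); Q + G → Z (k = 3.10 M⁻¹ s⁻¹, Ea = 57.0 kJ mol⁻¹); Q + E → L (k = 5.00 M⁻¹ s⁻¹, Ea = 44.0 kJ mol⁻¹); D ⇌ Q, rate k5*(cs5 - [Q]) while solid is left; crystals form when [Q] > cs5 (solubility = 1.90 M, k = 0.00570 s⁻¹); 2 J → X (k = 1.20 × 10⁻⁶ M⁻¹ s⁻¹, Ea = 100 kJ mol⁻¹); (constants at 110 °C) Red has lost 86.1% of its J, and my 54.6% of that gives 47.0%; its own share is 51.5%, and amber's is 23.8%, below the 49.7% it needed. In blue at 1.65 min, E falls back 1.6 times as fast as it goes on to L. The neighbour like blue with 0.80 M of D holds 0.400 equiv of D per J, ends with 0% D and 59.5% J, and has a Z share of 20.1%.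

(The numbers in the tables stem from a simulated flask from invented constants; scatter was added.)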